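**Plan**

1. Retrosynthetic cuts, in order: the C3–CH2 bond between the γ-lactone (ring A) and ring B (enolate benzylation); the lactone ring, back to a ring C benzylic bromide and a pentenoyl imide; the O1–C2 ether bond of the dihydrobenzofuran; and, in both diarylpropane units, the aldol C–C bond between the aryl-bearing carbon and the carbinol carbon.
2. Enabling feature: O1–C2 is a benzylic ether and C2 sits para to the oxygen substituent of ring D, so C2 can ionise to a quinone-methide-type cation next to the fixed C3 centre and be closed by the ring C phenol oxygen, whatever the carbinol configuration of the open precursor.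
3. Forward: one arylacetyl oxazolidinone (from 5-bromo-o-vanillin) and O-benzylvanillin give both halves. Boron syn aldol, reduction and acid closure make the ring C/D dihydrofuran first; MgCl2 anti aldol and reduction make the open ring B/E diol.
4. The dihydrobenzofuran bromide is homologated to its benzylic bromide and built into the (R)-β-benzyl-γ-butyrolactone (ring A, the second ring to arise) by auxiliary alkylation and alkene cleavage. The ring B/E benzylic bromide then alkylates the lactone enolate, and fluoride followed by hydrogenolysis unmasks the target.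
5. Stereochemistry: (S)-4-benzyloxazolidinone fixes the aryl-bearing carbon in both aldols (opposite senses from the boron and the magnesium enolate) and, in the anti aldol, the open carbinol. Dihydrobenzofuran C2 follows from C3 in the key step. (R)-4-Benzyloxazolidinone fixes lactone C4, which directs C3 by trans alkylation.

Key step: step 8

Remark: ring letters are A = γ-lactone, B = benzene ring on the lactone C3 arm (carries the open diol), C = benzo ring of the dihydrobenzofuran, D = aryl on dihydrobenzofuran C2, E = aryl on the open carbinol. TBS = tert-butyldimethylsilyl, TMS = trimethylsilyl, Bn = benzyl, Piv = pivaloyl.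
Remark: the boron aldol adduct and the two diols that follow it are drawn as the expected syn (1S) isomers; any carbinol epimer is carried along unseparated, because the key step erases that centre.

**Route**

Step 1
Reactants: 1 5-bromo-2-hydroxy-3-methoxybenzaldehyde
Product: 2 5-bromo-2-(TBS-oxy)-3-methoxybenzaldehyde
Conditions: TBSCl, imidazole, DMF, rt
Reagents that add atoms: tert-butyldimethylsilyl chloride, CC(C)(C)[Si](C)(C)Cl
Why: Silyl ether formation on a phenol masks the ring B/C phenol with the one group that fluoride can later remove in the presence of the aryl bromide and the benzyl ethers.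

Step 2
Reactants: 2 5-bromo-2-(TBS-oxy)-3-methoxybenzaldehyde
Product: 3 tert-butyl[4-bromo-2-methoxy-6-(2-methoxyethenyl)phenoxy]dimethylsilane (E/Z mixture)
Conditions: MeOCH2PPh3Cl, NaN(SiMe3)2, THF, 0 °C; then 2, −78 °C → rt
Reagents that add atoms: (methoxymethyl)triphenylphosphonium chloride, [Cl-].COC[P+](c1ccccc1)(c1ccccc1)c1ccccc1
Why: Wittig methoxymethylenation of an aromatic aldehyde should give the enol ether as a one-carbon homologation handle, its double-bond geometry being irrelevant.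

Step 3
Reactants: 3 tert-butyl[4-bromo-2-methoxy-6-(2-methoxyethenyl)phenoxy]dimethylsilane
Product: 5 [5-bromo-2-(TBS-oxy)-3-methoxyphenyl]acetic acid, via arylacetaldehyde 4 (not isolated)
Conditions: 2 M HCl, THF, 40 °C; cool; then t-BuOH, 2-methyl-2-butene, NaH2PO4, aq NaClO2, 0 °C → rt
Reagents that add atoms: water, O; sodium chlorite, [Na+].[O-]Cl=O
Why: Acid hydrolysis of the enol ether followed by Pinnick oxidation of the sensitive arylacetaldehyde in the same flask should give the arylacetic acid while the hindered aryl silyl ether and the bromide stay intact.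

Step 4
Reactants: 5 [5-bromo-2-(TBS-oxy)-3-methoxyphenyl]acetic acid; 6 (S)-4-benzyl-1,3-oxazolidin-2-one
Product: 8 (4S)-4-benzyl-3-{[5-bromo-2-(TBS-oxy)-3-methoxyphenyl]acetyl}-1,3-oxazolidin-2-one, via pivalic mixed anhydride 7 (not isolated)
Conditions: PivCl, Et3N, THF, −20 °C; then LiCl, 6, −20 °C → rt
Reagents that add atoms: none
Why: N-Acylation of the oxazolidinone through the mixed pivalic anhydride under LiCl/Et3N activation is the standard mild way to an arylacetyl imide and creates no stereocentre.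

Step 5
Reactants: 8 (4S)-4-benzyl-3-{[5-bromo-2-(TBS-oxy)-3-methoxyphenyl]acetyl}-1,3-oxazolidin-2-one; 9 4-(benzyloxy)-3-methoxybenzaldehyde
Product: 10 (4S)-4-benzyl-3-[(2S,3S)-3-(4-benzyloxy-3-methoxyphenyl)-2-[5-bromo-2-(TBS-oxy)-3-methoxyphenyl]-3-hydroxypropanoyl]-1,3-oxazolidin-2-one
Conditions: Bu2BOTf, i-Pr2NEt, CH2Cl2, −78 → 0 °C; 9, −78 → 0 °C; then pH 7 buffer, MeOH, H2O2, 0 °C
Reagents that add atoms: none
Why: In this Evans boron aldol the Z-boron enolate should react through a closed Zimmerman–Traxler chair on the face away from the auxiliary benzyl group, which fixes the aryl-bearing carbon as 2S (the later C3 of the dihydrobenzofuran) and should give the syn carbinol, whose configuration is not needed later.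

Step 6
Reactants: 10 syn aldol imide
Product: 11 (1S,2R)-1-(4-benzyloxy-3-methoxyphenyl)-2-[5-bromo-2-(TBS-oxy)-3-methoxyphenyl]propane-1,3-diol
Conditions: LiBH4, THF, MeOH (2 equiv), 0 °C
Reagents that add atoms: none
Why: Reductive removal of the auxiliary with LiBH4 should give the 1,3-diol and return the oxazolidinone without touching the stereocentres, and a possible shift of the silyl group from the phenol to an alkoxide is harmless because the next step removes it.

Step 7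
Reactants: 11 (1S,2R)-1-(4-benzyloxy-3-methoxyphenyl)-2-[5-bromo-2-(TBS-oxy)-3-methoxyphenyl]propane-1,3-diol
Product: 12 (1S,2R)-1-(4-benzyloxy-3-methoxyphenyl)-2-(5-bromo-2-hydroxy-3-methoxyphenyl)propane-1,3-diol
Conditions: Bu4NF, AcOH, THF, 0 °C
Reagents that add atoms: none
Why: Buffered fluoride desilylation should free the ring C phenol without ionising the benzylic alcohol.

Step 8
Reactants: 12 (1S,2R)-1-(4-benzyloxy-3-methoxyphenyl)-2-(5-bromo-2-hydroxy-3-methoxyphenyl)propane-1,3-diol (any 1R epimer included)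
Product: 13 [(2S,3R)-2-(4-benzyloxy-3-methoxyphenyl)-5-bromo-7-methoxy-2,3-dihydro-1-benzofuran-3-yl]methanol
Conditions: TsOH·H2O (10 mol%), CH2Cl2 (0.01 M), 0 °C → rt
Reagents that add atoms: none
Why: Protonation of the benzylic hydroxyl and loss of water should give a planar cation delocalised onto the para benzyloxy oxygen of ring D (an O-alkylated quinone methide), so the carbinol configuration is erased and both epimers enter one intermediate, which the ortho phenol oxygen of ring C captures to form the O1–C2 bond. The closest known reaction type is the acid-catalysed cyclodehydration of 2-(2-hydroxyaryl)-1-arylpropane-1,3-diols to trans-2-aryl-3-hydroxymethyl-2,3-dihydrobenzofurans. The dihydrofuran ring closes by 5-exo-trig attack of the phenol oxygen on the cationic carbon. The new C2 centre (S) is controlled by C3: the oxygen should add to the face anti to the CH2OH group, and because the closure is reversible under acid the more stable trans isomer is also the thermodynamic product. The step needs ionisation of the secondary para-alkoxybenzylic hydroxyl only, which the primary alcohol cannot match, and ring closure in preference to loss of formaldehyde or intermolecular capture, which the proximity of the phenol, high dilution and low temperature should secure.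

Step 9
Reactants: 13 [(2S,3R)-2-(4-benzyloxy-3-methoxyphenyl)-5-bromo-7-methoxy-2,3-dihydro-1-benzofuran-3-yl]methanol
Product: 14 (2S,3R)-2-(4-benzyloxy-3-methoxyphenyl)-5-bromo-3-[(TBS-oxy)methyl]-7-methoxy-2,3-dihydro-1-benzofuran
Conditions: TBSCl, imidazole, DMF, rt
Reagents that add atoms: tert-butyldimethylsilyl chloride, CC(C)(C)[Si](C)(C)Cl
Why: Silylation of the only free hydroxyl protects the primary alcohol against the organolithium and enolate steps that follow.

Step 10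
Reactants: 14 (2S,3R)-2-(4-benzyloxy-3-methoxyphenyl)-5-bromo-3-[(TBS-oxy)methyl]-7-methoxy-2,3-dihydro-1-benzofuran
Product: 16 {(2S,3R)-2-(4-benzyloxy-3-methoxyphenyl)-3-[(TBS-oxy)methyl]-7-methoxy-2,3-dihydro-1-benzofuran-5-yl}methanol, via aldehyde 15 (not isolated)
Conditions: n-BuLi, THF, −78 °C; DMF, −78 → 0 °C; then MeOH, NaBH4, 0 °C
Reagents that add atoms: N,N-dimethylformamide, CN(C)C=O
Why: Bromine–lithium exchange, formylation with DMF and borohydride reduction in the same pot should turn the aryl bromide into the benzylic alcohol, the two stereocentres being remote and not acidic at −78 °C.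

Step 11
Reactants: 16 {(2S,3R)-2-(4-benzyloxy-3-methoxyphenyl)-3-[(TBS-oxy)methyl]-7-methoxy-2,3-dihydro-1-benzofuran-5-yl}methanol
Product: 17 (2S,3R)-2-(4-benzyloxy-3-methoxyphenyl)-5-(bromomethyl)-3-[(TBS-oxy)methyl]-7-methoxy-2,3-dihydro-1-benzofuran
Conditions: CBr4, PPh3, CH2Cl2, 0 °C; used at once
Reagents that add atoms: carbon tetrabromide, BrC(Br)(Br)Br
Why: Appel bromination converts the electron-rich benzylic alcohol into the bromide under neutral conditions that spare the silyl and benzyl ethers.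

Step 12
Reactants: 18 (R)-4-benzyl-1,3-oxazolidin-2-one; 19 pent-4-enoyl chloride
Product: 20 (4R)-4-benzyl-3-(pent-4-enoyl)-1,3-oxazolidin-2-one
Conditions: n-BuLi, THF, −78 °C; then 19, −78 → 0 °C
Reagents that add atoms: none
Why: N-Acylation of the lithiated oxazolidinone with an acid chloride is routine and creates no stereocentre.

Step 13
Reactants: 20 (4R)-4-benzyl-3-(pent-4-enoyl)-1,3-oxazolidin-2-one; 17 ring C/D benzylic bromide
Product: 21 (4R)-4-benzyl-3-[(2S)-2-({(2S,3R)-2-(4-benzyloxy-3-methoxyphenyl)-3-[(TBS-oxy)methyl]-7-methoxy-2,3-dihydro-1-benzofuran-5-yl}methyl)pent-4-enoyl]-1,3-oxazolidin-2-one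
Conditions: NaN(SiMe3)2, THF, −78 °C; then 17, −78 → −30 °C
Reagents that add atoms: none
Why: In this Evans asymmetric alkylation the chelated Z-sodium enolate should be benzylated on the face opposite the auxiliary benzyl group, which sets the new centre as 2S, the future C4 (R) of the lactone.

Step 14
Reactants: 21 alkylated pentenoyl imide
Product: 22 (2S)-2-({(2S,3R)-2-(4-benzyloxy-3-methoxyphenyl)-3-[(TBS-oxy)methyl]-7-methoxy-2,3-dihydro-1-benzofuran-5-yl}methyl)pent-4-en-1-ol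
Conditions: LiBH4, THF, MeOH (2 equiv), 0 °C
Reagents that add atoms: none
Why: Reductive cleavage of the imide with LiBH4 should give the primary alcohol and return the auxiliary without epimerising the α-centre.

Step 15
Reactants: 22 (2S)-2-(arylmethyl)pent-4-en-1-ol
Product: 23 (4R)-4-({(2S,3R)-2-(4-benzyloxy-3-methoxyphenyl)-3-[(TBS-oxy)methyl]-7-methoxy-2,3-dihydro-1-benzofuran-5-yl}methyl)oxolan-2-ol (anomer mixture)
Conditions: OsO4 (2 mol%), NaIO4, 2,6-lutidine, dioxane/H2O (3:1), rt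
Reagents that add atoms: sodium periodate, [Na+].[O-]I(=O)(=O)=O (terminal oxidant; its oxygen reaches carbon through catalytic OsO4)
Why: Lemieux–Johnson cleavage of the terminal alkene should give the aldehyde, which closes onto the primary hydroxyl as the five-membered lactol, and the electron-rich arenes tolerate this oxidant pair.

Step 16
Reactants: 23 lactol
Product: 24 (4R)-4-({(2S,3R)-2-(4-benzyloxy-3-methoxyphenyl)-3-[(TBS-oxy)methyl]-7-methoxy-2,3-dihydro-1-benzofuran-5-yl}methyl)oxolan-2-one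
Conditions: TEMPO (10 mol%), PhI(OAc)2, CH2Cl2, rt
Reagents that add atoms: none
Why: Oxoammonium oxidation (TEMPO/PhI(OAc)2) of a lactol to the γ-lactone is neutral and should leave the benzyl ethers, the silyl ether and the stereocentres alone.

Step 17
Reactants: 8 (4S)-4-benzyl-3-{[5-bromo-2-(TBS-oxy)-3-methoxyphenyl]acetyl}-1,3-oxazolidin-2-one; 9 4-(benzyloxy)-3-methoxybenzaldehyde
Product: 25 (4S)-4-benzyl-3-[(2R,3S)-3-(4-benzyloxy-3-methoxyphenyl)-2-[5-bromo-2-(TBS-oxy)-3-methoxyphenyl]-3-(TMS-oxy)propanoyl]-1,3-oxazolidin-2-one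
Conditions: MgCl2 (20 mol%), Et3N, TMSCl, EtOAc, rt
Reagents that add atoms: chlorotrimethylsilane, C[Si](C)(C)Cl
Why: In this magnesium-halide-catalysed direct anti aldol of an N-acyloxazolidinone with a non-enolisable aromatic aldehyde, the chelated Z-magnesium enolate should react on the face away from the auxiliary benzyl group through a boat transition state with silyl trapping of the aldolate, which sets the ring B-bound carbon as 2R (opposite in sense to step 5) and the carbinol as 3S, anti to it.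

Step 18
Reactants: 25 anti aldol imide TMS ether
Product: 27 (1S,2S)-1-(4-benzyloxy-3-methoxyphenyl)-2-[5-bromo-2-(TBS-oxy)-3-methoxyphenyl]propane-1,3-diol, via trimethylsilyl ether alcohol 26 (not isolated)
Conditions: LiBH4, THF, MeOH (2 equiv), 0 °C; then 10% aq citric acid, MeOH, 0 °C
Reagents that add atoms: none
Why: Reductive cleavage of the auxiliary while the carbinol oxygen is still silylated closes the retro-aldol pathway, and mild aqueous acid then hydrolyses the labile trimethylsilyl ether without ionising the carbinol.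

Step 19
Reactants: 27 (1S,2S)-1-(4-benzyloxy-3-methoxyphenyl)-2-[5-bromo-2-(TBS-oxy)-3-methoxyphenyl]propane-1,3-diol
Product: 28 (1S,2S)-1-(4-benzyloxy-3-methoxyphenyl)-2-[5-bromo-2-(TBS-oxy)-3-methoxyphenyl]-1,3-bis(TBS-oxy)propane
Conditions: TBSOTf, 2,6-lutidine, CH2Cl2, −40 → 0 °C
Reagents that add atoms: tert-butyldimethylsilyl triflate, CC(C)(C)[Si](C)(C)OS(=O)(=O)C(F)(F)F
Why: Exhaustive silylation with the silyl triflate under base buffering should protect the primary and the hindered benzylic hydroxyl, and would also re-silylate the phenol if the aryl silyl group had migrated in step 18.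

Step 20
Reactants: 28 tris-TBS aryl bromide
Product: 30 {3-[(1S,2S)-1-(4-benzyloxy-3-methoxyphenyl)-1,3-bis(TBS-oxy)propan-2-yl]-4-(TBS-oxy)-5-methoxyphenyl}methanol, via aldehyde 29 (not isolated)
Conditions: n-BuLi, THF, −78 °C; DMF, −78 → 0 °C; then MeOH, NaBH4, 0 °C
Reagents that add atoms: N,N-dimethylformamide, CN(C)C=O
Why: Bromine–lithium exchange, formylation and in-pot borohydride reduction, as in step 10, should give the ring B benzylic alcohol with the silyl ethers and both stereocentres intact.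

Step 21
Reactants: 30 ring B/E benzylic alcohol
Product: 31 (1S,2S)-1-(4-benzyloxy-3-methoxyphenyl)-2-[5-(bromomethyl)-2-(TBS-oxy)-3-methoxyphenyl]-1,3-bis(TBS-oxy)propane
Conditions: CBr4, PPh3, CH2Cl2, 0 °C; used at once
Reagents that add atoms: carbon tetrabromide, BrC(Br)(Br)Br
Why: Appel bromination gives the benzylic bromide under neutral conditions compatible with the three silyl ethers.

Step 22
Reactants: 24 (4R)-β-benzyl lactone; 31 ring B/E benzylic bromide
Product: 32 (3R,4R)-3-{3-[(1S,2S)-1-(4-benzyloxy-3-methoxyphenyl)-1,3-bis(TBS-oxy)propan-2-yl]-4-(TBS-oxy)-5-methoxybenzyl}-4-({(2S,3R)-2-(4-benzyloxy-3-methoxyphenyl)-3-[(TBS-oxy)methyl]-7-methoxy-2,3-dihydro-1-benzofuran-5-yl}methyl)oxolan-2-one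
Conditions: LiN(SiMe3)2, THF, −78 °C; then 31, DMPU, −78 → −40 °C
Reagents that add atoms: none
Why: Alkylation of the lithium enolate of a β-substituted γ-butyrolactone with a benzylic bromide should occur anti to the C4 substituent, giving the trans-3,4-dibenzyl lactone with C3 as R, as in the standard assembly of dibenzylbutyrolactone lignans.

Step 23
Reactants: 32 fully protected lactone
Product: 33 (3R,4R)-3-{3-[(1S,2S)-1-(4-benzyloxy-3-methoxyphenyl)-1,3-dihydroxypropan-2-yl]-4-hydroxy-5-methoxybenzyl}-4-{[(2S,3R)-2-(4-benzyloxy-3-methoxyphenyl)-3-(hydroxymethyl)-7-methoxy-2,3-dihydro-1-benzofuran-5-yl]methyl}oxolan-2-one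
Conditions: Bu4NF, AcOH, THF, 0 °C → rt
Reagents that add atoms: none
Why: Buffered fluoride should remove the four silyl groups without acid, so the freed ring B phenol cannot close onto the carbinol, and without strong base, so the trans lactone is unaffected.

Step 24
Reactants: 33 bis(benzyl ether)
Product: 34 (3R,4R)-3-{3-[(1S,2S)-1,3-dihydroxy-1-(4-hydroxy-3-methoxyphenyl)propan-2-yl]-4-hydroxy-5-methoxybenzyl}-4-{[(2S,3R)-2-(4-hydroxy-3-methoxyphenyl)-3-(hydroxymethyl)-7-methoxy-2,3-dihydro-1-benzofuran-5-yl]methyl}oxolan-2-one (target)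
Conditions: H2 (1 atm), 10% Pd/C, EtOAc/MeOH, rt
Reagents that add atoms: none
Why: Catalytic hydrogenolysis of the two aryl benzyl ethers under neutral conditions should be faster than cleavage of the benzylic carbinol or of the O1–C2 bond and leaves all six stereocentres and the acid-sensitive open diol untouched.

**Compound list**

1 | 5-bromo-2-hydroxy-3-methoxybenzaldehyde | COc1cc(Br)cc(C=O)c1O | starting material
2 | 5-bromo-2-[(tert-butyldimethylsilyl)oxy]-3-methoxybenzaldehyde | COc1cc(Br)cc(C=O)c1O[Si](C)(C)C(C)(C)C | intermediate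
3 | tert-butyl[4-bromo-2-methoxy-6-(2-methoxyethenyl)phenoxy]dimethylsilane (E/Z mixture) | COC=Cc1cc(Br)cc(OC)c1O[Si](C)(C)C(C)(C)C | intermediate
4 | {5-bromo-2-[(tert-butyldimethylsilyl)oxy]-3-methoxyphenyl}acetaldehyde | O=CCc1cc(Br)cc(OC)c1O[Si](C)(C)C(C)(C)C | intermediate
5 | {5-bromo-2-[(tert-butyldimethylsilyl)oxy]-3-methoxyphenyl}acetic acid | OC(=O)Cc1cc(Br)cc(OC)c1O[Si](C)(C)C(C)(C)C | intermediate
6 | (S)-4-benzyl-1,3-oxazolidin-2-one | O=C1N[C@@H](Cc2ccccc2)CO1 | starting material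
7 | {5-bromo-2-[(tert-butyldimethylsilyl)oxy]-3-methoxyphenyl}acetic pivalic anhydride | CC(C)(C)C(=O)OC(=O)Cc1cc(Br)cc(OC)c1O[Si](C)(C)C(C)(C)C | intermediate
8 | (4S)-4-benzyl-3-({5-bromo-2-[(tert-butyldimethylsilyl)oxy]-3-methoxyphenyl}acetyl)-1,3-oxazolidin-2-one | O=C1OC[C@H](Cc2ccccc2)N1C(=O)Cc1cc(Br)cc(OC)c1O[Si](C)(C)C(C)(C)C | intermediate
9 | 4-(benzyloxy)-3-methoxybenzaldehyde | COc1cc(C=O)ccc1OCc1ccccc1 | starting material
10 | (4S)-4-benzyl-3-[(2S,3S)-3-[4-(benzyloxy)-3-methoxyphenyl]-2-{5-bromo-2-[(tert-butyldimethylsilyl)oxy]-3-methoxyphenyl}-3-hydroxypropanoyl]-1,3-oxazolidin-2-one | O=C1OC[C@H](Cc2ccccc2)N1C(=O)[C@H]([C@H](O)c1ccc(OCc2ccccc2)c(OC)c1)c1cc(Br)cc(OC)c1O[Si](C)(C)C(C)(C)C | intermediate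
11 | (1S,2R)-1-[4-(benzyloxy)-3-methoxyphenyl]-2-{5-bromo-2-[(tert-butyldimethylsilyl)oxy]-3-methoxyphenyl}propane-1,3-diol | OC[C@H]([C@H](O)c1ccc(OCc2ccccc2)c(OC)c1)c1cc(Br)cc(OC)c1O[Si](C)(C)C(C)(C)C | intermediate
12 | (1S,2R)-1-[4-(benzyloxy)-3-methoxyphenyl]-2-(5-bromo-2-hydroxy-3-methoxyphenyl)propane-1,3-diol | OC[C@H]([C@H](O)c1ccc(OCc2ccccc2)c(OC)c1)c1cc(Br)cc(OC)c1O | intermediate
13 | [(2S,3R)-2-[4-(benzyloxy)-3-methoxyphenyl]-5-bromo-7-methoxy-2,3-dihydro-1-benzofuran-3-yl]methanol | Brc1cc(OC)c2c(c1)[C@H](CO)[C@@H](c1ccc(OCc3ccccc3)c(OC)c1)O2 | intermediate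
14 | (2S,3R)-2-[4-(benzyloxy)-3-methoxyphenyl]-5-bromo-3-{[(tert-butyldimethylsilyl)oxy]methyl}-7-methoxy-2,3-dihydro-1-benzofuran | Brc1cc(OC)c2c(c1)[C@H](CO[Si](C)(C)C(C)(C)C)[C@@H](c1ccc(OCc3ccccc3)c(OC)c1)O2 | intermediate
15 | (2S,3R)-2-[4-(benzyloxy)-3-methoxyphenyl]-3-{[(tert-butyldimethylsilyl)oxy]methyl}-7-methoxy-2,3-dihydro-1-benzofuran-5-carbaldehyde | O=Cc1cc(OC)c2c(c1)[C@H](CO[Si](C)(C)C(C)(C)C)[C@@H](c1ccc(OCc3ccccc3)c(OC)c1)O2 | intermediate
16 | [(2S,3R)-2-[4-(benzyloxy)-3-methoxyphenyl]-3-{[(tert-butyldimethylsilyl)oxy]methyl}-7-methoxy-2,3-dihydro-1-benzofuran-5-yl]methanol | OCc1cc(OC)c2c(c1)[C@H](CO[Si](C)(C)C(C)(C)C)[C@@H](c1ccc(OCc3ccccc3)c(OC)c1)O2 | intermediate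
17 | (2S,3R)-2-[4-(benzyloxy)-3-methoxyphenyl]-5-(bromomethyl)-3-{[(tert-butyldimethylsilyl)oxy]methyl}-7-methoxy-2,3-dihydro-1-benzofuran | BrCc1cc(OC)c2c(c1)[C@H](CO[Si](C)(C)C(C)(C)C)[C@@H](c1ccc(OCc3ccccc3)c(OC)c1)O2 | intermediate
18 | (R)-4-benzyl-1,3-oxazolidin-2-one | O=C1N[C@H](Cc2ccccc2)CO1 | starting material
19 | pent-4-enoyl chloride | C=CCCC(Cl)=O | starting material
20 | (4R)-4-benzyl-3-(pent-4-enoyl)-1,3-oxazolidin-2-one | O=C1OC[C@@H](Cc2ccccc2)N1C(=O)CCC=C | intermediate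
21 | (4R)-4-benzyl-3-[(2S)-2-({(2S,3R)-2-[4-(benzyloxy)-3-methoxyphenyl]-3-{[(tert-butyldimethylsilyl)oxy]methyl}-7-methoxy-2,3-dihydro-1-benzofuran-5-yl}methyl)pent-4-enoyl]-1,3-oxazolidin-2-one | O=C1OC[C@@H](Cc2ccccc2)N1C(=O)[C@@H](CC=C)Cc1cc(OC)c2c(c1)[C@H](CO[Si](C)(C)C(C)(C)C)[C@@H](c1ccc(OCc3ccccc3)c(OC)c1)O2 | intermediate
22 | (2S)-2-({(2S,3R)-2-[4-(benzyloxy)-3-methoxyphenyl]-3-{[(tert-butyldimethylsilyl)oxy]methyl}-7-methoxy-2,3-dihydro-1-benzofuran-5-yl}methyl)pent-4-en-1-ol | OC[C@@H](CC=C)Cc1cc(OC)c2c(c1)[C@H](CO[Si](C)(C)C(C)(C)C)[C@@H](c1ccc(OCc3ccccc3)c(OC)c1)O2 | intermediate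
23 | (4R)-4-({(2S,3R)-2-[4-(benzyloxy)-3-methoxyphenyl]-3-{[(tert-butyldimethylsilyl)oxy]methyl}-7-methoxy-2,3-dihydro-1-benzofuran-5-yl}methyl)oxolan-2-ol (anomer mixture) | OC1OC[C@@H](C1)Cc1cc(OC)c2c(c1)[C@H](CO[Si](C)(C)C(C)(C)C)[C@@H](c1ccc(OCc3ccccc3)c(OC)c1)O2 | intermediate
24 | (4R)-4-({(2S,3R)-2-[4-(benzyloxy)-3-methoxyphenyl]-3-{[(tert-butyldimethylsilyl)oxy]methyl}-7-methoxy-2,3-dihydro-1-benzofuran-5-yl}methyl)oxolan-2-one | O=C1OC[C@@H](C1)Cc1cc(OC)c2c(c1)[C@H](CO[Si](C)(C)C(C)(C)C)[C@@H](c1ccc(OCc3ccccc3)c(OC)c1)O2 | intermediate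
25 | (4S)-4-benzyl-3-[(2R,3S)-3-[4-(benzyloxy)-3-methoxyphenyl]-2-{5-bromo-2-[(tert-butyldimethylsilyl)oxy]-3-methoxyphenyl}-3-[(trimethylsilyl)oxy]propanoyl]-1,3-oxazolidin-2-one | O=C1OC[C@H](Cc2ccccc2)N1C(=O)[C@@H]([C@H](O[Si](C)(C)C)c1ccc(OCc2ccccc2)c(OC)c1)c1cc(Br)cc(OC)c1O[Si](C)(C)C(C)(C)C | intermediate
26 | (2S,3S)-3-[4-(benzyloxy)-3-methoxyphenyl]-2-{5-bromo-2-[(tert-butyldimethylsilyl)oxy]-3-methoxyphenyl}-3-[(trimethylsilyl)oxy]propan-1-ol | OC[C@@H]([C@H](O[Si](C)(C)C)c1ccc(OCc2ccccc2)c(OC)c1)c1cc(Br)cc(OC)c1O[Si](C)(C)C(C)(C)C | intermediate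
27 | (1S,2S)-1-[4-(benzyloxy)-3-methoxyphenyl]-2-{5-bromo-2-[(tert-butyldimethylsilyl)oxy]-3-methoxyphenyl}propane-1,3-diol | OC[C@@H]([C@H](O)c1ccc(OCc2ccccc2)c(OC)c1)c1cc(Br)cc(OC)c1O[Si](C)(C)C(C)(C)C | intermediate
28 | (1S,2S)-1-[4-(benzyloxy)-3-methoxyphenyl]-2-{5-bromo-2-[(tert-butyldimethylsilyl)oxy]-3-methoxyphenyl}-1,3-bis[(tert-butyldimethylsilyl)oxy]propane | CC(C)(C)[Si](C)(C)OC[C@@H]([C@H](O[Si](C)(C)C(C)(C)C)c1ccc(OCc2ccccc2)c(OC)c1)c1cc(Br)cc(OC)c1O[Si](C)(C)C(C)(C)C | intermediate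
29 | 3-[(1S,2S)-1-[4-(benzyloxy)-3-methoxyphenyl]-1,3-bis[(tert-butyldimethylsilyl)oxy]propan-2-yl]-4-[(tert-butyldimethylsilyl)oxy]-5-methoxybenzaldehyde | CC(C)(C)[Si](C)(C)OC[C@@H]([C@H](O[Si](C)(C)C(C)(C)C)c1ccc(OCc2ccccc2)c(OC)c1)c1cc(C=O)cc(OC)c1O[Si](C)(C)C(C)(C)C | intermediate
30 | {3-[(1S,2S)-1-[4-(benzyloxy)-3-methoxyphenyl]-1,3-bis[(tert-butyldimethylsilyl)oxy]propan-2-yl]-4-[(tert-butyldimethylsilyl)oxy]-5-methoxyphenyl}methanol | CC(C)(C)[Si](C)(C)OC[C@@H]([C@H](O[Si](C)(C)C(C)(C)C)c1ccc(OCc2ccccc2)c(OC)c1)c1cc(CO)cc(OC)c1O[Si](C)(C)C(C)(C)C | intermediate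
31 | (1S,2S)-1-[4-(benzyloxy)-3-methoxyphenyl]-2-{5-(bromomethyl)-2-[(tert-butyldimethylsilyl)oxy]-3-methoxyphenyl}-1,3-bis[(tert-butyldimethylsilyl)oxy]propane | CC(C)(C)[Si](C)(C)OC[C@@H]([C@H](O[Si](C)(C)C(C)(C)C)c1ccc(OCc2ccccc2)c(OC)c1)c1cc(CBr)cc(OC)c1O[Si](C)(C)C(C)(C)C | intermediate
32 | (3R,4R)-3-{3-[(1S,2S)-1-[4-(benzyloxy)-3-methoxyphenyl]-1,3-bis[(tert-butyldimethylsilyl)oxy]propan-2-yl]-4-[(tert-butyldimethylsilyl)oxy]-5-methoxybenzyl}-4-({(2S,3R)-2-[4-(benzyloxy)-3-methoxyphenyl]-3-{[(tert-butyldimethylsilyl)oxy]methyl}-7-methoxy-2,3-dihydro-1-benzofuran-5-yl}methyl)oxolan-2-one | COc1cc([C@@H](O[Si](C)(C)C(C)(C)C)[C@H](CO[Si](C)(C)C(C)(C)C)c2cc(C[C@H]3C(=O)OC[C@@H]3Cc3cc(OC)c4c(c3)[C@H](CO[Si](C)(C)C(C)(C)C)[C@@H](c3ccc(OCc5ccccc5)c(OC)c3)O4)cc(OC)c2O[Si](C)(C)C(C)(C)C)ccc1OCc1ccccc1 | intermediate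
33 | (3R,4R)-3-{3-[(1S,2S)-1-[4-(benzyloxy)-3-methoxyphenyl]-1,3-dihydroxypropan-2-yl]-4-hydroxy-5-methoxybenzyl}-4-({(2S,3R)-2-[4-(benzyloxy)-3-methoxyphenyl]-3-(hydroxymethyl)-7-methoxy-2,3-dihydro-1-benzofuran-5-yl}methyl)oxolan-2-one | COc1cc([C@@H](O)[C@H](CO)c2cc(C[C@H]3C(=O)OC[C@@H]3Cc3cc(OC)c4c(c3)[C@H](CO)[C@@H](c3ccc(OCc5ccccc5)c(OC)c3)O4)cc(OC)c2O)ccc1OCc1ccccc1 | intermediate
34 | (3R,4R)-3-{3-[(1S,2S)-1,3-dihydroxy-1-(4-hydroxy-3-methoxyphenyl)propan-2-yl]-4-hydroxy-5-methoxybenzyl}-4-{[(2S,3R)-2-(4-hydroxy-3-methoxyphenyl)-3-(hydroxymethyl)-7-methoxy-2,3-dihydro-1-benzofuran-5-yl]methyl}oxolan-2-one | COc1cc([C@@H](O)[C@H](CO)c2cc(C[C@H]3C(=O)OC[C@@H]3Cc3cc(OC)c4c(c3)[C@H](CO)[C@@H](c3ccc(O)c(OC)c3)O4)cc(OC)c2O)ccc1O | target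

**Step count and risks**

Total step count: 24. Longest linear sequence: 18 steps (1–11, 13–16, 22–24).

Three steps most likely to fail:

1. Step 17 (anti aldol). What may go wrong: the amine-mediated soft enolisation may epimerise the α-aryl centre or let the aldolate revert before it is silylated, so that anti selectivity and facial control are eroded. The fallback sets out from acid 5 (with oxazolidinone 18) and comes back at 28. Acid 5 is coupled with 18 as in step 4 to give the enantiomeric (4R)-imide F1. A Bu2BOTf/i-Pr2NEt syn aldol with 9 gives the (2R,3R)-syn adduct F2, and LiBH4 gives the (1R,2S)-diol F3. TBSCl/imidazole silylates the primary hydroxyl to give the mono-silyl ether F4. Mitsunobu esterification (4-nitrobenzoic acid, PPh3, DIAD, toluene, −20 °C) inverts the carbinol and gives the (1S,2S)-nitrobenzoate F5. K2CO3 in MeOH removes the ester and the aryl silyl group to give the phenol diol F6. TBSOTf/2,6-lutidine then silylates the phenol and the carbinol, which is 28.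

2. Step 8 (key ring closure). What may go wrong: the benzylic cation may fragment with loss of formaldehyde from the free CH2OH arm, or be captured between molecules, faster than the phenol closes the ring. The fallback keeps the same O1–C2 bond formation but acylates the primary oxygen so that fragmentation is shut down; it sets out from 11 and comes back at 13. PivCl/pyridine (CH2Cl2, 0 °C) acylates the primary hydroxyl selectively to give the pivalate F7. Bu4NF/AcOH frees the phenol to give the hydroxy pivalate F8. The same acid treatment (or BF3·OEt2 at −40 °C) closes the ring to the dihydrobenzofuran pivalate F9. i-Bu2AlH (CH2Cl2, −78 °C) removes the pivaloyl group and gives 13.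

3. Step 24 (final hydrogenolysis). What may go wrong: once the para phenols are free, the benzylic carbinol C–O bond or the O1–C2 bond may be hydrogenolysed along with the benzyl ethers. The fallback reverses the order of the two deprotections; it sets out from 32 and comes back at 34. The benzyl ethers of 32 are hydrogenolysed (H2, 10% Pd/C, EtOAc) while the carbinol is still a bulky silyl ether and every alcohol is masked, giving the tetrasilyl bisphenol F10. Bu4NF/AcOH in THF at 0 °C then removes the four silyl groups and gives 34 directly.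

Further compounds
F1 | step 17 | (4R)-4-benzyl-3-({5-bromo-2-[(tert-butyldimethylsilyl)oxy]-3-methoxyphenyl}acetyl)-1,3-oxazolidin-2-one | O=C1OC[C@@H](Cc2ccccc2)N1C(=O)Cc1cc(Br)cc(OC)c1O[Si](C)(C)C(C)(C)C
F2 | step 17 | (4R)-4-benzyl-3-[(2R,3R)-3-[4-(benzyloxy)-3-methoxyphenyl]-2-{5-bromo-2-[(tert-butyldimethylsilyl)oxy]-3-methoxyphenyl}-3-hydroxypropanoyl]-1,3-oxazolidin-2-one | O=C1OC[C@@H](Cc2ccccc2)N1C(=O)[C@@H]([C@@H](O)c1ccc(OCc2ccccc2)c(OC)c1)c1cc(Br)cc(OC)c1O[Si](C)(C)C(C)(C)C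
F3 | step 17 | (1R,2S)-1-[4-(benzyloxy)-3-methoxyphenyl]-2-{5-bromo-2-[(tert-butyldimethylsilyl)oxy]-3-methoxyphenyl}propane-1,3-diol | OC[C@@H]([C@@H](O)c1ccc(OCc2ccccc2)c(OC)c1)c1cc(Br)cc(OC)c1O[Si](C)(C)C(C)(C)C
F4 | step 17 | (1R,2S)-1-[4-(benzyloxy)-3-methoxyphenyl]-2-{5-bromo-2-[(tert-butyldimethylsilyl)oxy]-3-methoxyphenyl}-3-[(tert-butyldimethylsilyl)oxy]propan-1-ol | CC(C)(C)[Si](C)(C)OC[C@@H]([C@@H](O)c1ccc(OCc2ccccc2)c(OC)c1)c1cc(Br)cc(OC)c1O[Si](C)(C)C(C)(C)C
F5 | step 17 | (1S,2S)-1-[4-(benzyloxy)-3-methoxyphenyl]-2-{5-bromo-2-[(tert-butyldimethylsilyl)oxy]-3-methoxyphenyl}-3-[(tert-butyldimethylsilyl)oxy]propyl 4-nitrobenzoate | CC(C)(C)[Si](C)(C)OC[C@@H]([C@H](OC(=O)c1ccc(cc1)[N+](=O)[O-])c1ccc(OCc2ccccc2)c(OC)c1)c1cc(Br)cc(OC)c1O[Si](C)(C)C(C)(C)C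
F6 | step 17 | (1S,2S)-1-[4-(benzyloxy)-3-methoxyphenyl]-2-(5-bromo-2-hydroxy-3-methoxyphenyl)-3-[(tert-butyldimethylsilyl)oxy]propan-1-ol | CC(C)(C)[Si](C)(C)OC[C@@H]([C@H](O)c1ccc(OCc2ccccc2)c(OC)c1)c1cc(Br)cc(OC)c1O
F7 | step 8 | (2R,3S)-3-[4-(benzyloxy)-3-methoxyphenyl]-2-{5-bromo-2-[(tert-butyldimethylsilyl)oxy]-3-methoxyphenyl}-3-hydroxypropyl 2,2-dimethylpropanoate | CC(C)(C)C(=O)OC[C@H]([C@H](O)c1ccc(OCc2ccccc2)c(OC)c1)c1cc(Br)cc(OC)c1O[Si](C)(C)C(C)(C)C
F8 | step 8 | (2R,3S)-3-[4-(benzyloxy)-3-methoxyphenyl]-2-(5-bromo-2-hydroxy-3-methoxyphenyl)-3-hydroxypropyl 2,2-dimethylpropanoate | CC(C)(C)C(=O)OC[C@H]([C@H](O)c1ccc(OCc2ccccc2)c(OC)c1)c1cc(Br)cc(OC)c1O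
F9 | step 8 | [(2S,3R)-2-[4-(benzyloxy)-3-methoxyphenyl]-5-bromo-7-methoxy-2,3-dihydro-1-benzofuran-3-yl]methyl 2,2-dimethylpropanoate | Brc1cc(OC)c2c(c1)[C@H](COC(=O)C(C)(C)C)[C@@H](c1ccc(OCc3ccccc3)c(OC)c1)O2
F10 | step 24 | (3R,4R)-3-{3-[(1S,2S)-1,3-bis[(tert-butyldimethylsilyl)oxy]-1-(4-hydroxy-3-methoxyphenyl)propan-2-yl]-4-[(tert-butyldimethylsilyl)oxy]-5-methoxybenzyl}-4-({(2S,3R)-3-{[(tert-butyldimethylsilyl)oxy]methyl}-2-(4-hydroxy-3-methoxyphenyl)-7-methoxy-2,3-dihydro-1-benzofuran-5-yl}methyl)oxolan-2-one | COc1cc([C@@H](O[Si](C)(C)C(C)(C)C)[C@H](CO[Si](C)(C)C(C)(C)C)c2cc(C[C@H]3C(=O)OC[C@@H]3Cc3cc(OC)c4c(c3)[C@H](CO[Si](C)(C)C(C)(C)C)[C@@H](c3ccc(O)c(OC)c3)O4)cc(OC)c2O[Si](C)(C)C(C)(C)C)ccc1O
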